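Assumption (one remark on the chemistry): 4-(methoxymethoxy)benzaldehyde is treated as a purchasable aldehyde (otherwise it is one MOM protection from 4-hydroxybenzaldehyde), and the propargylic alcohol is used as the racemate because its carbinol carbon ends as sp2 C2 of the flavone.

## Structural features

The target is a flavone: ring A (benzo) is fused to ring C (4-pyranone), and ring B, a 4-hydroxyphenyl group, sits on C2. Ring A is fully substituted, with OH on C5, OMe on C6, OH on C7 and, on C8, C2 of an N-methylpyrrolidine attached through a C(sp2)–C(sp3) bond. That pyrrolidine carbon is the only stereocentre (R); it has no stereogenic neighbour, so only absolute configuration has to be controlled. It is a benzylic amine carbon ortho to the C7 hydroxyl and to O1 and para to the C5 oxygen, so heterolysis of its C–N bond towards an ortho-quinone methide (under acid, or on heating a free aminophenol) would erase the configuration. Other sensitive points are the three phenols, the single aryl methyl ether that must outlast every deprotection, and the pyranone carbonyl, which forbids a late hydride reduction of a carbamate. The real difficulty is to make the C8–pyrrolidine bond enantioselectively at a carbon flanked by two oxygen-bearing carbons, and then to build ring C beside it without heat, acid or oxidant reaching the benzylic centre. The key step uses the fact that, once C8 carries the pyrrolidine, the oxygen on C8a has only one hydrogen-bearing ortho carbon, C4a: a propargyl ether on that oxygen can rearrange only to C4a, and the same oxygen then closes onto the former propargylic carbon to make O1–C2 of ring C.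

## Logic of the disconnections

22 ⇒ 21. The N–CH3 bond is cut first. A methyl group can be put on a secondary amine by iminium formation and hydride transfer at room temperature, which touches neither the pyranone nor the stereocentre. Leaving it to the end lets the nitrogen stay a carbamate through every thermal and oxidative step and removes any need to reduce a carbamate once the C4 carbonyl exists. The forward step must work on a free aminotriphenol without alkylating carbon; ring A has no open position, which helps.

21 ⇒ 20. Three O–CH2OCH3 bonds and the N–CO2C(CH3)3 bond are cut together. All four groups fall to one acid treatment while the C6 methyl ether is inert, so one step replaces separate phenol and amine unmasking. The acid is met only after ring A has been deactivated by the C4 carbonyl, which is when the benzylic C–N bond is least prone to ionise. The demand is that the acid step stays mild and short.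

20 ⇒ 19 ⇒ 18. No skeletal bond is cut; the C2=C3 double bond of 20 is taken back to the saturated ketone 19, and the C4 carbonyl of 19 to the C3=C4 alkene of 18. The reason is that the key step delivers ring C at the chromene oxidation level. Forward, oxygen must go to C4 and not C3, which a hydrogen-atom-transfer oxidation secures through the C4 benzylic radical, and the ketone must then be dehydrogenated under non-acidic conditions. The nitrogen is still a carbamate in both steps, so no amine is exposed to an oxidant.

18 ⇒ 15. This is the strategic cut: C4–C4a and O1–C2 of ring C. It removes a ring and reduces the problem to an aryl propargyl ether on the C8a oxygen. C4a is the only open ortho carbon, so no regiochemical choice arises, and no acylation of the crowded, electron-rich ring is needed. The forward step must run below the temperature at which the Boc group fragments. The Boc group that directs the lithiation is kept as the nitrogen mask, so the trioxygenated benzylic carbamate never meets acid in a carbamate exchange.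

15 ⇒ 11 + 14, and 14 ⇒ 12 + 13. The propargylic C–O bond is cut, then the C–C bond between the carbinol carbon and the alkyne. This separates ring B with C2–C4 from ring A with the pyrrolidine, and both halves come from simple materials. The etherification has to alkylate a hindered phenol on oxygen with a secondary, ionisable alcohol; the configuration at that carbon does not matter.

11 ⇒ 10 ⇒ 6 + 7. After the benzyl mask on the C8a oxygen is returned (10), the aryl–pyrrolidine bond is cut. This is the only bond at the stereocentre that can be formed with reliable absolute control from an achiral pyrrolidine, and it reduces the problem to an aryl bromide and a carbamate. The C8a oxygen must be masked because a free phenol would protonate the organozinc reagent; a benzyl ether is compact, inert to the coupling and removable by hydrogenolysis beside MOM and Boc. The forward coupling must succeed at a bromide flanked by two alkoxy groups.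

6 ⇒ 5 ⇒ 4 ⇒ 2 ⇒ 1. The C–Br bond, the benzyl ether, the C–O bond para to the methoxy group (via C–B) and the two MOM ethers are removed in turn. The oxygen para to the methoxy group cannot be introduced by electrophilic substitution, which would go ortho to the ring oxygens; a sterically governed C–H borylation reaches exactly that carbon. This is why the C5/C7 oxygens carry MOM and not benzyl ethers: benzyl rings would offer unhindered aryl C–H bonds to the borylation catalyst. Bromination needs no selectivity because the two open positions of 5 are equivalent.

## Other disconnections considered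

Alternative 1: The pyrrolidine is taken apart at its benzylic carbon: pyrrolidine N–C2 and C2–C3 are cut together, and C3–C4 is cut as an alkene.
- Forward: hispidulin A1 would be formylated at C8, its only free ring A carbon, to aldehyde A2. A three-component borono-Mannich (Petasis) reaction of A2 with an N-methylated allylic amine and a vinylboronic ester under a chiral diol would give the bis-allylic amine A3. Ring-closing metathesis with a ruthenium alkylidene (second-generation Grubbs catalyst) would give dihydropyrrole A4, and saturation of its alkene would give 22.
- In its favour: the C7 hydroxyl ortho to the aldehyde is the handle this condensation needs to bind boron. The N-methyl group arrives with the amine. The route is about four steps from A1 with no protecting groups, which is clearly better in step economy than the chosen plan. It is also catalytic in the chiral controller, where the chosen plan uses a stoichiometric diamine.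
- Against it here: the enantioselective version is best established for simpler aldehydes. In A2 the formyl group is wedged between the C7 hydroxyl and O1, belongs to an electron-poor chromone, and competes with three acidic phenols for boron and for the diol. A3 and A4 are free ortho-hydroxybenzylic tertiary amines, the arrangement that ionises to an ortho-quinone methide, and in A4 the stereocentre is also allylic, so loss of configuration, alkene migration and aromatisation to a pyrrole are all plausible. Metathesis would need the amine as its salt, and the last reduction must spare the C2=C3 bond of ring C and the benzylic C–N bond.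
- Comparison: structurally it is more convergent (better). Mechanistically the chosen plan is stronger, because it carries the stereocentre as a non-ionisable carbamate through every hot or oxidising step. On step economy Alternative 1 wins.

Alternative 2: Pyrrolidine C2–C3 and C4–C5 are cut, a (3+2) retron of an azomethine ylide on the ring A carbon and a two-carbon acceptor.
- Forward: the glycine imine A5 of the ring A aldehyde, as its chiral monovalent-copper ylide, would add an aryl vinyl sulfone to give the exo adduct A6. Reductive desulfonylation, excision of the ester carbon (hydrolysis and radical decarboxylation) and N-methylation would follow, and only then would ring C be built (MOM removal, C-acylation at the open ring carbon, cyclodehydration).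
- In its favour: this is a highly developed catalytic asymmetric reaction that closes the heterocycle and sets the benzylic centre in one step, and it avoids the hindered C(sp2)–C(sp3) coupling. On reliability of enantiocontrol and on economy of the chiral source it is the equal or the better of the chosen plan. The benzylic centre of A6 is labelled S only because the sulfonyl-bearing carbon outranks the aryl group; its spatial arrangement is that of R in 22.
- Against it here: the ester and sulfone are installed only to be removed, which costs three to four steps. The carbanion or radical formed in the desulfonylation is β to the ring nitrogen, so ring opening by elimination is a risk. The imine carbon carries a di-ortho-substituted, electron-rich aryl group, which slows ylide formation and addition. The whole flavone still has to be assembled afterwards on a ring bearing a basic or carbamate nitrogen.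
- Comparison: structurally it is linear and builds the easy ring first. Mechanistically its stereo-defining step is at least as secure as the sparteine lithiation. On step economy the chosen plan is well ahead.

Alternative 3: Only the pyrrolidine N–C2 bond is cut, leaving an open-chain carbamate on an 8-alkenyl flavone.
- Forward: A1 would be halogenated at C8 and cross-coupled to give the (E)-alkenyl carbamate A7. A chiral phosphoric acid would convert the ortho-hydroxystyrene unit of A7 into an ortho-quinone methide ion pair, and the carbamate nitrogen would add to the benzylic carbon to close the five-membered ring as A8. Hydrogenolysis of the benzyl carbamate and reductive methylation would finish.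
- In its favour: it turns the liability of the target, the ortho-hydroxybenzylic position, into the handle of the asymmetric step. It needs no phenol protection, is catalytic, and is about four to five steps from A1, so it is better than the chosen plan in step and atom economy.
- Against it here: the quinone methide must form from a ring A conjugated to the C4 carbonyl, whose C7 hydroxyl is a vinylogous acid, so protonation of the alkene is far less favourable than for the electron-rich ortho-vinylphenols where this reactivity is established. The chelated C5 hydroxyl, the carbonyl and the ring B phenol are competing binding sites for the catalyst. The addition is in principle reversible under the same acid, which would erode the enantiomeric purity. Polyphenolic flavones dissolve poorly in the non-polar media such catalysts need.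
- Comparison: structurally it is the shortest and most direct of all (better). Mechanistically it rests on ionising exactly the bond the chosen plan keeps from ionising, so its stereochemical outcome is the least predictable. On step economy it is better; on confidence the chosen plan is better.

Key step: step 9

## Route

Step 1
Reactants: 1 2-methoxybenzene-1,3-diol
Product: 2 2-methoxy-1,3-bis(methoxymethoxy)benzene
Conditions: NaH, MOMCl, THF–DMF, 0 °C → rt
Reagents that add atoms: chloromethyl methyl ether, COCCl
Why: Williamson-type O-alkylation of both phenoxides by the α-chloro ether; MOM is chosen because it has no aryl C–H to compete in step 2, survives base, organometallics and heat, and falls with the Boc group in one acid step at the end.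

Step 2
Reactants: 2 2-methoxy-1,3-bis(methoxymethoxy)benzene
Product: 4 4-methoxy-3,5-bis(methoxymethoxy)phenol, via arylboronic ester 3 (not isolated)
Conditions: [Ir(OMe)(cod)]2 (cat.), dtbpy, B2pin2, THF, 80 °C; then aq. NaOH, H2O2, 0 °C → rt
Reagents that add atoms: bis(pinacolato)diboron, CC1(C)OB(OC1(C)C)B1OC(C)(C)C(C)(C)O1 (boryl group of 3); hydrogen peroxide, OO (oxygen of 4)
Why: Iridium-catalysed C–H borylation is governed by sterics and should reach only the C–H para to the methoxy group, the one position with no ortho substituent; oxidation of the C–B bond (1,2-aryl shift on the boron peroxide) then gives the phenol that electrophilic substitution cannot deliver.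

Step 3
Reactants: 4 4-methoxy-3,5-bis(methoxymethoxy)phenol
Product: 5 5-(benzyloxy)-2-methoxy-1,3-bis(methoxymethoxy)benzene
Conditions: BnBr, K2CO3, DMF, rt
Reagents that add atoms: benzyl bromide, BrCc1ccccc1
Why: Williamson ether synthesis; the future C8a oxygen must be masked because a free phenol would protonate the organozinc reagent of step 5, and a benzyl ether is compact, inert to that coupling and removable by hydrogenolysis beside MOM and Boc.

Step 4
Reactants: 5 5-(benzyloxy)-2-methoxy-1,3-bis(methoxymethoxy)benzene
Product: 6 1-(benzyloxy)-2-bromo-4-methoxy-3,5-bis(methoxymethoxy)benzene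
Conditions: NBS, MeCN, 0 °C
Reagents that add atoms: N-bromosuccinimide, O=C1CCC(=O)N1Br
Why: Electrophilic aromatic bromination; the two open ring positions are equivalent by symmetry and each is ortho or para to three oxygens, and the first bromine deactivates and crowds the ring enough for one equivalent to stop at the monobromide.

Step 5
Reactants: 7 tert-butyl pyrrolidine-1-carboxylate; 6 1-(benzyloxy)-2-bromo-4-methoxy-3,5-bis(methoxymethoxy)benzene
Product: 10 tert-butyl (2R)-2-[6-(benzyloxy)-3-methoxy-2,4-bis(methoxymethoxy)phenyl]pyrrolidine-1-carboxylate, via lithiated carbamate 8 (not isolated), via organozinc chloride 9 (not isolated)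
Conditions: 7, s-BuLi, (−)-sparteine, MTBE, −78 °C; ZnCl2, −78 °C → rt; then 6, Pd(OAc)2 (cat.), t-Bu3P·HBF4, rt → 40 °C
Reagents that add atoms: sec-butyllithium, CCC(C)[Li] (lithium of 8); zinc chloride, Cl[Zn]Cl (zinc and chlorine of 9); 10 itself contains only atoms of 6 and 7
Why: Sparteine-mediated asymmetric α-deprotonation of the Boc carbamate removes the pro-S hydrogen to give 8, transmetalation to zinc proceeds with retention to the configurationally stable 9, and the Negishi coupling also proceeds with retention, so the R centre is set by the chiral diamine. A monoligated t-Bu3P–palladium catalyst is the type suited to a secondary alkylzinc and an electron-rich, di-ortho-substituted aryl bromide.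

Step 6
Reactants: 10 tert-butyl (2R)-2-[6-(benzyloxy)-3-methoxy-2,4-bis(methoxymethoxy)phenyl]pyrrolidine-1-carboxylate
Product: 11 tert-butyl (2R)-2-[6-hydroxy-3-methoxy-2,4-bis(methoxymethoxy)phenyl]pyrrolidine-1-carboxylate
Conditions: H2 (1 atm), Pd/C, EtOAc, rt
Reagents that add atoms: none
Why: Hydrogenolysis of the aryl benzyl ether under neutral conditions; MOM acetals and the Boc group are inert, and the benzylic C–N bond of an N-acyl amine is not cleaved under these conditions, so the stereocentre is untouched.

Step 7
Reactants: 12 4-(methoxymethoxy)benzaldehyde; 13 ethynylmagnesium bromide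
Product: 14 1-[4-(methoxymethoxy)phenyl]prop-2-yn-1-ol (racemic)
Conditions: THF, 0 °C; aq. NH4Cl
Reagents that add atoms: none
Why: Grignard 1,2-addition of the acetylide to the aldehyde; the new carbinol centre needs no control because it becomes sp2 C2 of the flavone.

Step 8
Reactants: 11 tert-butyl (2R)-2-[6-hydroxy-3-methoxy-2,4-bis(methoxymethoxy)phenyl]pyrrolidine-1-carboxylate; 14 1-[4-(methoxymethoxy)phenyl]prop-2-yn-1-ol
Product: 15 tert-butyl (2R)-2-[3-methoxy-2,4-bis(methoxymethoxy)-6-({1-[4-(methoxymethoxy)phenyl]prop-2-yn-1-yl}oxy)phenyl]pyrrolidine-1-carboxylate (both epimers at the propargylic carbon)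
Conditions: PPh3, DIAD, toluene, 0 °C → rt
Reagents that add atoms: none
Why: Mitsunobu etherification with the phenol (pKa about 10) as the acidic partner and the secondary propargylic alcohol as the activated one; the neutral conditions leave MOM, Boc and the terminal alkyne alone, and the configuration created at the propargylic carbon is irrelevant.

Step 9
Reactants: 15 tert-butyl (2R)-2-[3-methoxy-2,4-bis(methoxymethoxy)-6-({1-[4-(methoxymethoxy)phenyl]prop-2-yn-1-yl}oxy)phenyl]pyrrolidine-1-carboxylate
Product: 18 tert-butyl (2R)-2-{6-methoxy-5,7-bis(methoxymethoxy)-2-[4-(methoxymethoxy)phenyl]-2H-chromen-8-yl}pyrrolidine-1-carboxylate (both epimers at chromene C2), via ortho-allenylphenol 16 (not isolated), via ortho-quinone methide 17 (not isolated)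
Conditions: PhNEt2, 160 °C, N2
Reagents that add atoms: none
Why: Heating starts an aromatic propargyl Claisen rearrangement: the [3,3] shift joins the alkyne terminus to C4a and breaks the O–C(propargylic) bond, and enolisation of the dienone gives allenylphenol 16. A 1,5-hydrogen shift from the phenolic oxygen to the central allene carbon then gives the (Z)-dienone 17, whose thermal, disrotatory oxa-6π electrocyclisation closes the six-membered ring C through the carbonyl oxygen, re-forming O1–C2 and restoring the aromaticity of ring A. The closest known reaction type is the thermal conversion of aryl propargyl ethers into 2H-chromenes. Chromene C2 is the only new stereocentre; nothing controls it, both epimers are expected, and control is unnecessary because C2 becomes sp2 in step 11. The selectivity that matters is positional and the substrate secures it: C8 carries the pyrrolidine, so C4a is the only ortho carbon that can rearomatise after the shift, and a shift towards C8 can only revert. Chromene formation, not benzofuran formation, is favoured by the neutral, weakly basic amine solvent, free of fluoride or alkoxide. The aryl group on the propargylic carbon weakens the breaking C–O bond, which should let the [3,3] step run near 160 °C, below the range in which an N,N-dialkyl Boc carbamate fragments. The carbamate keeps the nitrogen non-basic, so the benzylic C–N bond next to the transient phenol should not ionise and the R centre should be carried through unchanged.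

Step 10
Reactants: 18 tert-butyl (2R)-2-{6-methoxy-5,7-bis(methoxymethoxy)-2-[4-(methoxymethoxy)phenyl]-2H-chromen-8-yl}pyrrolidine-1-carboxylate
Product: 19 tert-butyl (2R)-2-{6-methoxy-5,7-bis(methoxymethoxy)-2-[4-(methoxymethoxy)phenyl]-4-oxo-3,4-dihydro-2H-chromen-8-yl}pyrrolidine-1-carboxylate (both epimers at C2)
Conditions: FeCl2 (cat.), neocuproine, PhSiH3, EtOH, air, rt
Reagents that add atoms: dioxygen, O=O
Why: Iron-catalysed Wacker-type oxidation by metal-hydride hydrogen-atom transfer (Mukaiyama-type): the hydrogen atom adds to C3 to give the C4 radical, benzylic to the electron-rich ring A, which is trapped by O2 and collapses to the ketone. This Markovnikov sense places the oxygen on C4, and the conditions are neutral, so MOM and Boc persist.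

Step 11
Reactants: 19 tert-butyl (2R)-2-{6-methoxy-5,7-bis(methoxymethoxy)-2-[4-(methoxymethoxy)phenyl]-4-oxo-3,4-dihydro-2H-chromen-8-yl}pyrrolidine-1-carboxylate
Product: 20 tert-butyl (2R)-2-{6-methoxy-5,7-bis(methoxymethoxy)-2-[4-(methoxymethoxy)phenyl]-4-oxo-4H-chromen-8-yl}pyrrolidine-1-carboxylate
Conditions: I2, pyridine, 90 °C
Reagents that add atoms: none
Why: Iodine–pyridine dehydrogenation of a flavanone to a flavone (enolisation, α-iodination at C3, loss of HI), driven by conjugation of the new C2=C3 bond with ring B and the carbonyl; the basic medium protects the acid-labile groups, the C2 epimers converge, and ring A has no open position for iodination.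

Step 12
Reactants: 20 tert-butyl (2R)-2-{6-methoxy-5,7-bis(methoxymethoxy)-2-[4-(methoxymethoxy)phenyl]-4-oxo-4H-chromen-8-yl}pyrrolidine-1-carboxylate
Product: 21 5,7-dihydroxy-2-(4-hydroxyphenyl)-6-methoxy-8-[(2R)-pyrrolidin-2-yl]-4H-chromen-4-one
Conditions: HCl (3 M), MeOH, rt → 40 °C; then aq. NaHCO3, 0 °C; used at once
Reagents that add atoms: none
Why: Acid-catalysed acetal exchange with methanol removes the three MOM groups and acidolysis removes the Boc group, while the aryl methyl ether is inert. Ring A is now deactivated by the C4 carbonyl and the liberated amine is protonated throughout, so heterolysis of the benzylic C–N bond should be slow under these mild conditions.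

Step 13
Reactants: 21 5,7-dihydroxy-2-(4-hydroxyphenyl)-6-methoxy-8-[(2R)-pyrrolidin-2-yl]-4H-chromen-4-one
Product: 22 5,7-dihydroxy-2-(4-hydroxyphenyl)-6-methoxy-8-[(2R)-1-methylpyrrolidin-2-yl]-4H-chromen-4-one
Conditions: aq. HCHO, 2-picoline–borane, MeOH–AcOH, 0 °C → rt
Reagents that add atoms: formaldehyde, C=O
Why: Reductive amination of the secondary amine with formaldehyde and a mild amine–borane, which does not reduce the vinylogous-ester carbonyl of the flavone; any N,O-aminal formed with the C7 hydroxyl is reduced to the same N-methyl amine. Ring A has no free carbon for a Mannich reaction, and the stereocentre takes no part.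

## Compound list

1 | 2-methoxybenzene-1,3-diol | COc1c(O)cccc1O | starting material
2 | 2-methoxy-1,3-bis(methoxymethoxy)benzene | COCOc1cccc(OCOC)c1OC | intermediate
3 | 2-[4-methoxy-3,5-bis(methoxymethoxy)phenyl]-4,4,5,5-tetramethyl-1,3,2-dioxaborolane | COCOc1cc(B2OC(C)(C)C(C)(C)O2)cc(OCOC)c1OC | intermediate
4 | 4-methoxy-3,5-bis(methoxymethoxy)phenol | COCOc1cc(O)cc(OCOC)c1OC | intermediate
5 | 5-(benzyloxy)-2-methoxy-1,3-bis(methoxymethoxy)benzene | COCOc1cc(OCc2ccccc2)cc(OCOC)c1OC | intermediate
6 | 1-(benzyloxy)-2-bromo-4-methoxy-3,5-bis(methoxymethoxy)benzene | COCOc1cc(OCc2ccccc2)c(Br)c(OCOC)c1OC | intermediate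
7 | tert-butyl pyrrolidine-1-carboxylate | CC(C)(C)OC(=O)N1CCCC1 | starting material
8 | tert-butyl (2S)-2-lithiopyrrolidine-1-carboxylate, as its (−)-sparteine complex (ligand not drawn) | [Li][C@H]1CCCN1C(=O)OC(C)(C)C | intermediate
9 | [(2S)-1-(tert-butoxycarbonyl)pyrrolidin-2-yl]zinc chloride | Cl[Zn][C@H]1CCCN1C(=O)OC(C)(C)C | intermediate
10 | tert-butyl (2R)-2-[6-(benzyloxy)-3-methoxy-2,4-bis(methoxymethoxy)phenyl]pyrrolidine-1-carboxylate | COCOc1cc(OCc2ccccc2)c([C@H]2CCCN2C(=O)OC(C)(C)C)c(OCOC)c1OC | intermediate
11 | tert-butyl (2R)-2-[6-hydroxy-3-methoxy-2,4-bis(methoxymethoxy)phenyl]pyrrolidine-1-carboxylate | COCOc1cc(O)c([C@H]2CCCN2C(=O)OC(C)(C)C)c(OCOC)c1OC | intermediate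
12 | 4-(methoxymethoxy)benzaldehyde | COCOc1ccc(C=O)cc1 | starting material
13 | ethynylmagnesium bromide | C#C[Mg]Br | starting material
14 | 1-[4-(methoxymethoxy)phenyl]prop-2-yn-1-ol (racemic) | C#CC(O)c1ccc(OCOC)cc1 | intermediate
15 | tert-butyl (2R)-2-[3-methoxy-2,4-bis(methoxymethoxy)-6-({1-[4-(methoxymethoxy)phenyl]prop-2-yn-1-yl}oxy)phenyl]pyrrolidine-1-carboxylate (both epimers at the propargylic carbon) | COCOc1cc(OC(C#C)c2ccc(OCOC)cc2)c([C@H]2CCCN2C(=O)OC(C)(C)C)c(OCOC)c1OC | intermediate
16 | tert-butyl (2R)-2-[2-hydroxy-5-methoxy-4,6-bis(methoxymethoxy)-3-{3-[4-(methoxymethoxy)phenyl]propa-1,2-dien-1-yl}phenyl]pyrrolidine-1-carboxylate | COc1c(OCOC)c([C@H]2CCCN2C(=O)OC(C)(C)C)c(O)c(C=C=Cc2ccc(OCOC)cc2)c1OCOC | intermediate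
17 | tert-butyl (2R)-2-[3-methoxy-2,4-bis(methoxymethoxy)-5-{3-[4-(methoxymethoxy)phenyl]prop-2-en-1-ylidene}-6-oxocyclohexa-1,3-dien-1-yl]pyrrolidine-1-carboxylate | COC1=C(OCOC)C(=CC=Cc2ccc(OCOC)cc2)C(=O)C([C@H]2CCCN2C(=O)OC(C)(C)C)=C1OCOC | intermediate
18 | tert-butyl (2R)-2-{6-methoxy-5,7-bis(methoxymethoxy)-2-[4-(methoxymethoxy)phenyl]-2H-chromen-8-yl}pyrrolidine-1-carboxylate (both epimers at chromene C2) | COc1c(OCOC)c([C@H]2CCCN2C(=O)OC(C)(C)C)c2OC(c3ccc(OCOC)cc3)C=Cc2c1OCOC | intermediate
19 | tert-butyl (2R)-2-{6-methoxy-5,7-bis(methoxymethoxy)-2-[4-(methoxymethoxy)phenyl]-4-oxo-3,4-dihydro-2H-chromen-8-yl}pyrrolidine-1-carboxylate (both epimers at C2) | COc1c(OCOC)c([C@H]2CCCN2C(=O)OC(C)(C)C)c2OC(c3ccc(OCOC)cc3)CC(=O)c2c1OCOC | intermediate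
20 | tert-butyl (2R)-2-{6-methoxy-5,7-bis(methoxymethoxy)-2-[4-(methoxymethoxy)phenyl]-4-oxo-4H-chromen-8-yl}pyrrolidine-1-carboxylate | COc1c(OCOC)c([C@H]2CCCN2C(=O)OC(C)(C)C)c2oc(-c3ccc(OCOC)cc3)cc(=O)c2c1OCOC | intermediate
21 | 5,7-dihydroxy-2-(4-hydroxyphenyl)-6-methoxy-8-[(2R)-pyrrolidin-2-yl]-4H-chromen-4-one | COc1c(O)c([C@H]2CCCN2)c2oc(-c3ccc(O)cc3)cc(=O)c2c1O | intermediate
22 | 5,7-dihydroxy-2-(4-hydroxyphenyl)-6-methoxy-8-[(2R)-1-methylpyrrolidin-2-yl]-4H-chromen-4-one | COc1c(O)c([C@H]2CCCN2C)c2oc(-c3ccc(O)cc3)cc(=O)c2c1O | target

## Step count and least certain steps

Total step count: 13. Longest linear sequence: 12 steps (steps 1–6 and 8–13); step 7 is a one-step side branch.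

Step 9 (key step). The most likely failure is thermal fragmentation of the Boc group, or attack of the transient C8a phenol on the carbamate carbonyl, at the temperature the [3,3] shift needs. Heterolysis of the doubly activated propargylic C–O bond could also compete with the pericyclic path. Fallback: from 15, treatment with a cationic monovalent-gold catalyst (Ph3PAuNTf2, CH2Cl2, rt) should give 18 directly by 6-endo-dig hydroarylation, in which C4a attacks the gold-activated alkyne terminus and protodeauration follows. This replaces the thermal cascade by π-acid catalysis at room temperature and rejoins the route at 18. It makes no new compound (F0).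

Step 5. Transmetalation and reductive elimination at an aryl–palladium centre flanked by two alkoxy groups may be slow. β-Hydride elimination from the pyrrolidinyl–palladium species and simple debromination of 6 would then take over. Fallback: from 6, bromine–lithium exchange (t-BuLi, THF, −78 °C) and transmetalation with MgBr2·OEt2 give the aryl Grignard reagent. This is added in CH2Cl2–toluene at −78 °C to (R)-N-[(1E)-4-chlorobutylidene]-2-methylpropane-2-sulfinamide F1, made from 4-chlorobutanal and (R)-tert-butanesulfinamide with CuSO4. The closed, magnesium-chelated transition-state model predicts the R carbon centre from the R auxiliary, giving (R)-N-{(1R)-1-[6-(benzyloxy)-3-methoxy-2,4-bis(methoxymethoxy)phenyl]-4-chlorobutyl}-2-methylpropane-2-sulfinamide F2. KOt-Bu in THF closes the ring by N-alkylation to (2R)-2-[6-(benzyloxy)-3-methoxy-2,4-bis(methoxymethoxy)phenyl]-1-[(R)-tert-butylsulfinyl]pyrrolidine F3. Brief HCl in MeOH at 0 °C, short enough to spare the aryl MOM ethers, removes the sulfinyl group to give (2R)-2-[6-(benzyloxy)-3-methoxy-2,4-bis(methoxymethoxy)phenyl]pyrrolidine F4. Boc2O with Et3N then returns to the route at 10.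

Step 8. The activated alkoxyphosphonium of the electron-rich, benzylic and propargylic alcohol may ionise before the hindered phenoxide attacks. That would lead to C-alkylation at the open ring carbon or to attack at the alkyne terminus. Fallback: from 14, acylation with methyl chloroformate and pyridine gives methyl 1-[4-(methoxymethoxy)phenyl]prop-2-yn-1-yl carbonate F5. F5 and 11 are then joined by copper-catalysed propargylic substitution (Cu(MeCN)4PF6 (cat.), i-Pr2NEt, MeOH, 0 °C), which runs through a copper allenylidene and is a known way to aryl propargyl ethers from phenols. This rejoins the route at 15.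

Step 10. The hydrogen-atom-transfer sequence may stall at the alcohol or peroxide oxidation level, or simply reduce the alkene. Abstraction of other activated hydrogens by oxygen-centred radicals is a lesser concern. Fallback: from 18, base-mediated prototropic isomerisation (KOt-Bu, DMSO, rt) should move the double bond into conjugation with ring B and give tert-butyl (2R)-2-{6-methoxy-5,7-bis(methoxymethoxy)-2-[4-(methoxymethoxy)phenyl]-4H-chromen-8-yl}pyrrolidine-1-carboxylate F6. Allylic oxidation of its doubly activated C4 methylene (t-BuOOH, Rh2(cap)4 (cat.), CH2Cl2, rt) then gives the flavone. This bypasses 19 and rejoins the route at 20.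

Step 11. In hot pyridine ring C may open by β-elimination to the 2'-hydroxychalcone, and the dehydrogenation may stay incomplete on this crowded ketone. Fallback: from 19, enolisation with in situ silylation (LiHMDS, TMSCl, THF, −78 °C) gives the silyl enol ether tert-butyl (2R)-2-{6-methoxy-5,7-bis(methoxymethoxy)-2-[4-(methoxymethoxy)phenyl]-4-[(trimethylsilyl)oxy]-2H-chromen-8-yl}pyrrolidine-1-carboxylate F7. Saegusa–Ito oxidation (Pd(OAc)2, MeCN, rt) dehydrogenates it and rejoins the route at 20.

## Further compounds

F1 | step 5 | (R)-N-[(1E)-4-chlorobutylidene]-2-methylpropane-2-sulfinamide | CC(C)(C)[S@@](=O)/N=C/CCCCl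
F2 | step 5 | (R)-N-{(1R)-1-[6-(benzyloxy)-3-methoxy-2,4-bis(methoxymethoxy)phenyl]-4-chlorobutyl}-2-methylpropane-2-sulfinamide | COCOc1cc(OCc2ccccc2)c([C@@H](CCCCl)N[S@](=O)C(C)(C)C)c(OCOC)c1OC
F3 | step 5 | (2R)-2-[6-(benzyloxy)-3-methoxy-2,4-bis(methoxymethoxy)phenyl]-1-[(R)-tert-butylsulfinyl]pyrrolidine | COCOc1cc(OCc2ccccc2)c([C@H]2CCCN2[S@](=O)C(C)(C)C)c(OCOC)c1OC
F4 | step 5 | (2R)-2-[6-(benzyloxy)-3-methoxy-2,4-bis(methoxymethoxy)phenyl]pyrrolidine | COCOc1cc(OCc2ccccc2)c([C@H]2CCCN2)c(OCOC)c1OC
F5 | step 8 | methyl 1-[4-(methoxymethoxy)phenyl]prop-2-yn-1-yl carbonate | C#CC(OC(=O)OC)c1ccc(OCOC)cc1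
F0 | step 9 | none | none
F6 | step 10 | tert-butyl (2R)-2-{6-methoxy-5,7-bis(methoxymethoxy)-2-[4-(methoxymethoxy)phenyl]-4H-chromen-8-yl}pyrrolidine-1-carboxylate | COc1c(OCOC)c([C@H]2CCCN2C(=O)OC(C)(C)C)c2OC(c3ccc(OCOC)cc3)=CCc2c1OCOC
F7 | step 11 | tert-butyl (2R)-2-{6-methoxy-5,7-bis(methoxymethoxy)-2-[4-(methoxymethoxy)phenyl]-4-[(trimethylsilyl)oxy]-2H-chromen-8-yl}pyrrolidine-1-carboxylate | COc1c(OCOC)c([C@H]2CCCN2C(=O)OC(C)(C)C)c2OC(c3ccc(OCOC)cc3)C=C(O[Si](C)(C)C)c2c1OCOC
A1 | alternative 1 | hispidulin, 5,7-dihydroxy-2-(4-hydroxyphenyl)-6-methoxy-4H-chromen-4-one | COc1c(O)cc2oc(-c3ccc(O)cc3)cc(=O)c2c1O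
A2 | alternative 1 | 5,7-dihydroxy-2-(4-hydroxyphenyl)-6-methoxy-4-oxo-4H-chromene-8-carbaldehyde | COc1c(O)c(C=O)c2oc(-c3ccc(O)cc3)cc(=O)c2c1O
A3 | alternative 1 | 5,7-dihydroxy-2-(4-hydroxyphenyl)-6-methoxy-8-{(1R)-1-[methyl(prop-2-en-1-yl)amino]prop-2-en-1-yl}-4H-chromen-4-one | COc1c(O)c([C@H](N(C)CC=C)C=C)c2oc(-c3ccc(O)cc3)cc(=O)c2c1O
A4 | alternative 1 | 5,7-dihydroxy-2-(4-hydroxyphenyl)-6-methoxy-8-[(2R)-1-methyl-2,5-dihydro-1H-pyrrol-2-yl]-4H-chromen-4-one | COc1c(O)c([C@H]2C=CCN2C)c2oc(-c3ccc(O)cc3)cc(=O)c2c1O
A5 | alternative 2 | methyl N-{(E)-[2,4-bis(benzyloxy)-3-methoxy-6-(methoxymethoxy)phenyl]methylidene}glycinate | COC(=O)C/N=C/c1c(OCOC)cc(OCc2ccccc2)c(OC)c1OCc1ccccc1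
A6 | alternative 2 | methyl (2S,4R,5S)-5-[2,4-bis(benzyloxy)-3-methoxy-6-(methoxymethoxy)phenyl]-4-(phenylsulfonyl)pyrrolidine-2-carboxylate (2,5-cis, 4,5-trans) | COc1c(OCc2ccccc2)cc(OCOC)c([C@H]2[C@H](S(=O)(=O)c3ccccc3)C[C@@H](C(=O)OC)N2)c1OCc1ccccc1
A7 | alternative 3 | benzyl N-{(3E)-4-[5,7-dihydroxy-2-(4-hydroxyphenyl)-6-methoxy-4-oxo-4H-chromen-8-yl]but-3-en-1-yl}carbamate | COc1c(O)c(/C=C/CCNC(=O)OCc2ccccc2)c2oc(-c3ccc(O)cc3)cc(=O)c2c1O
A8 | alternative 3 | benzyl (2R)-2-[5,7-dihydroxy-2-(4-hydroxyphenyl)-6-methoxy-4-oxo-4H-chromen-8-yl]pyrrolidine-1-carboxylate | COc1c(O)c([C@H]2CCCN2C(=O)OCc2ccccc2)c2oc(-c3ccc(O)cc3)cc(=O)c2c1O
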